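**Retrosynthetic overview**
1. The CH2OH group comes from CO2H by a final borane reduction. The carboxyl group is kept until then because it serves as directing group, then leaving group, then alcohol precursor.
2. The diarylmethane CH2 comes from a 3-arylphthalide. Base opens it, as phenolphthalein opens, to a quinone methide that is trapped by hydride, and the same pot removes all four acetates.
3. Key disconnection: the 3-arylphthalide comes from symmetric 3,5-diacetoxy-4-methoxybenzoic acid and 2,3-dibromo-4,5-diacetoxybenzaldehyde. The step is a Rh(III) carboxylate-directed C–H addition with lactonisation, used in place of Friedel–Crafts benzylation or ArLi + ArCHO.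
4. The aldehyde comes from 5-bromovanillin (bromination, demethylation, acetylation). The acid comes from 4-O-methylgallic acid (acetylation).
5. Rings: both benzene rings are bought. The only ring formed is the temporary γ-lactone, closed in the key step and opened in the next.

**Assumption:** the target SMILES has no stereocentre and no stereogenic double bond, so it is achiral and "single enantiomer" needs no stereocontrol. The one stereocentre that appears on the way (C3 of the phthalide) is formed racemic and erased in step 6.

**Step 1**
Reactants: 1 5-bromovanillin (3-bromo-4-hydroxy-5-methoxybenzaldehyde)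
Product: 2 5,6-dibromovanillin (2,3-dibromo-4-hydroxy-5-methoxybenzaldehyde)
Conditions: Br2 (1.2 equiv), Fe powder (5 mol %), AcOH, rt to 50 °C
Reagents that add atoms: bromine, BrBr
Why: Electrophilic aromatic bromination goes to the open position para to OMe (old C6) rather than the crowded site between CHO and OMe, which gives the contiguous Br/Br/OH/OMe pattern of ring B.

**Step 2**
Reactants: 2 5,6-dibromovanillin
Product: 3 2,3-dibromo-4,5-dihydroxybenzaldehyde
Conditions: AlCl3 (1.5 equiv), pyridine (5 equiv), CH2Cl2, reflux; then 2 M HCl
Reagents that add atoms: none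
Why: In this chelation-directed aryl methyl ether cleavage (AlCl3–pyridine), the aluminium phenoxide activates only the neighbouring OMe for SN2 demethylation, and CHO and both C–Br bonds are untouched.

**Step 3**
Reactants: 3 2,3-dibromo-4,5-dihydroxybenzaldehyde
Product: 4 2,3-dibromo-4,5-diacetoxybenzaldehyde
Conditions: Ac2O (3 equiv), pyridine, DMAP (5 mol %), CH2Cl2, 0 °C to rt
Reagents that add atoms: acetic anhydride, CC(=O)OC(C)=O
Why: DMAP-catalysed O-acylation masks the metal-binding, oxidisable catechol and makes the aldehyde more electrophilic for the key step, and basic conditions avoid acylal formation at CHO.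

**Step 4**
Reactants: 5 3,5-dihydroxy-4-methoxybenzoic acid (4-O-methylgallic acid)
Product: 6 3,5-diacetoxy-4-methoxybenzoic acid
Conditions: Ac2O (3 equiv), pyridine, 0 °C to rt; then H2O, 1 M HCl
Reagents that add atoms: acetic anhydride, CC(=O)OC(C)=O
Why: Phenol O-acetylation, as in the standard preparation of acetylated gallic acids, leaves the carboxylic acid free after the aqueous quench and keeps the molecule symmetric.

**Step 5 (key step)**
Reactants: 4 2,3-dibromo-4,5-diacetoxybenzaldehyde; 6 3,5-diacetoxy-4-methoxybenzoic acid (1.5 equiv)
Product: 8 (±)-3-(4,5-diacetoxy-2,3-dibromophenyl)-4,6-diacetoxy-5-methoxyisobenzofuran-1(3H)-one, via racemic hydroxy acid 7 (not isolated)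
Conditions: [Cp*RhCl2]2 (5 mol %), AgOTf (20 mol %), Ag2CO3 (25 mol %), 4 Å MS, 1,4-dioxane, 140 °C, sealed tube, Ar
Reagents that add atoms: none
Why: This is a Rh(III)-catalysed carboxylate-directed ortho C–H activation (CMD), aldehyde insertion and lactonisation cascade in which the two ortho C–H bonds of 6 are symmetry-equivalent and acidified by the adjacent OAc, the electron-poor aldehyde favours insertion, lactonisation makes the addition irreversible and removes the directing group so only one addition occurs, Cp*Rh(III) does not insert into ArBr, and the new C3 stereocentre is formed racemic and erased in step 6.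

**Step 6**
Reactants: 8 (±)-tetraacetoxy 3-arylphthalide
Product: 11 2-(2,3-dibromo-4,5-dihydroxybenzyl)-3,5-dihydroxy-4-methoxybenzoic acid, via racemic tetrahydroxy phthalide 9 (not isolated), via para-quinone methide acid 10 (not isolated)
Conditions: NaOH (2 M aq, 12 equiv), NaBH4 (6 equiv), degassed THF–H2O, 0 to 50 °C, Ar; then 2 M HCl to pH 2, 0 °C
Reagents that add atoms: none
Why: Proposed new method: hydroxide strips the four aryl acetates to give 9, whose phenoxides para (ring B O-4', ring A O-6) and ortho (ring A O-4) to the benzhydrylic carbon expel the lactone carboxylate by E1cB alkyl–oxygen cleavage just as phenolphthalein opens to its coloured quinone-methide dianion, and borohydride then adds 1,6 to the exocyclic methine of 10 with rearomatisation as the only irreversible exit, while carboxylate, OMe and ArBr are inert to NaBH4 in aqueous base and the stereocentre disappears; the closest known reaction types are the Zn/NaOH reduction of phenolphthalein to phenolphthalin and the NaBH4/aqueous NaOH deoxygenation of o/p-hydroxybenzyl alcohols and hydroxybenzophenones via quinone methides.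

**Step 7**
Reactants: 11 2-(2,3-dibromo-4,5-dihydroxybenzyl)-3,5-dihydroxy-4-methoxybenzoic acid
Product: 12 target, 3,4-dibromo-5-[[2,4-dihydroxy-6-(hydroxymethyl)-3-methoxyphenyl]methyl]benzene-1,2-diol
Conditions: BH3·THF (10 equiv), THF, 0 °C to rt; then H2O, sat. aq NH4Cl (no strong acid)
Reagents that add atoms: none
Why: Chemoselective borane reduction of the carboxylic acid proceeds through the acyloxyborane, the four phenols only form hydrolysable aryl borates with loss of H2, ArBr and OMe are inert, and the new CH2OH lies meta to both ring-A hydroxyls so no quinone-methide over-reduction is available.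

**Compound list**
1 | 5-bromovanillin (3-bromo-4-hydroxy-5-methoxybenzaldehyde) | O=Cc1cc(Br)c(O)c(OC)c1 | starting material
2 | 2,3-dibromo-4-hydroxy-5-methoxybenzaldehyde | O=Cc1cc(OC)c(O)c(Br)c1Br | intermediate
3 | 2,3-dibromo-4,5-dihydroxybenzaldehyde | O=Cc1cc(O)c(O)c(Br)c1Br | intermediate
4 | 2,3-dibromo-4,5-diacetoxybenzaldehyde | CC(=O)Oc1cc(C=O)c(Br)c(Br)c1OC(C)=O | intermediate
5 | 3,5-dihydroxy-4-methoxybenzoic acid | COc1c(O)cc(C(=O)O)cc1O | starting material
6 | 3,5-diacetoxy-4-methoxybenzoic acid | COc1c(OC(C)=O)cc(C(=O)O)cc1OC(C)=O | intermediate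
7 | (±)-3,5-diacetoxy-2-[(4,5-diacetoxy-2,3-dibromophenyl)(hydroxy)methyl]-4-methoxybenzoic acid (formed in the flask, step 5) | COc1c(OC(C)=O)cc(C(=O)O)c(C(O)c2cc(OC(C)=O)c(OC(C)=O)c(Br)c2Br)c1OC(C)=O | intermediate
8 | (±)-3-(4,5-diacetoxy-2,3-dibromophenyl)-4,6-diacetoxy-5-methoxyisobenzofuran-1(3H)-one | COc1c(OC(C)=O)cc2C(=O)OC(c3cc(OC(C)=O)c(OC(C)=O)c(Br)c3Br)c2c1OC(C)=O | intermediate
9 | (±)-3-(2,3-dibromo-4,5-dihydroxyphenyl)-4,6-dihydroxy-5-methoxyisobenzofuran-1(3H)-one (formed in the flask, step 6) | COc1c(O)cc2C(=O)OC(c3cc(O)c(O)c(Br)c3Br)c2c1O | intermediate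
10 | 2-[(E)-(2,3-dibromo-5-hydroxy-4-oxocyclohexa-2,5-dien-1-ylidene)methyl]-3,5-dihydroxy-4-methoxybenzoic acid (formed in the flask, step 6; drawn neutral, aryl anti to Br) | COc1c(O)cc(C(=O)O)c(/C=C2\C=C(O)C(=O)C(Br)=C2Br)c1O | intermediate
11 | 2-(2,3-dibromo-4,5-dihydroxybenzyl)-3,5-dihydroxy-4-methoxybenzoic acid | COc1c(O)cc(C(=O)O)c(Cc2cc(O)c(O)c(Br)c2Br)c1O | intermediate
12 | 3,4-dibromo-5-[[2,4-dihydroxy-6-(hydroxymethyl)-3-methoxyphenyl]methyl]benzene-1,2-diol (CNP0333037.0, achiral) | COc1c(O)cc(CO)c(Cc2cc(O)c(O)c(Br)c2Br)c1O | target

**Total step count:** 7.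
**Longest linear sequence:** 6 (steps 1, 2, 3, 5, 6, 7).

**Three steps most likely to fail**

Step 5. The C–H bond is flanked by OAc, the aldehyde carries an ortho bromine, insertion is reversible, and the acetates must survive 140 °C. The fallback gives up C–H metalation for a classical electrophilic substitution. It sets out from 4 and 5. The free phenolic acid 5 and aldehyde 4 are warmed in CF3CO2H at 50 °C. The ring carbon ortho and para to the two free hydroxyls attacks the protonated aldehyde, and the carbinol lactonises at once. This gives (±)-3-(4,5-diacetoxy-2,3-dibromophenyl)-4,6-dihydroxy-5-methoxyisobenzofuran-1(3H)-one F1. F1 goes into the unchanged step 6 conditions, where loss of its two acetates gives 9, and the route is rejoined at 9.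

Step 6. The delocalised quinone-methide anion may be too weak an electrophile, borate may tie up the catechol, or hydride may add at the β-bromo enone carbon. The fallback moves from anionic E1cB/hydride chemistry to cationic chemistry. It sets out from 8. HCl generated from AcCl in MeOH at rt transesterifies the four acetates, and 9 is isolated. Et3SiH (3 equiv) in CF3CO2H/CH2Cl2 at 0 °C to rt then carries out an ionic hydrogenation. The protonated lactone ionises to a benzhydryl cation stabilised by the para and ortho hydroxyls, and the silane captures it. The route is rejoined at 11. This fallback makes no compound outside the list (F0).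

Step 7. The polyphenolic acid may form insoluble borates or reduce incompletely. The fallback replaces electrophilic borane on the acid with nucleophilic aluminium hydride on an ester. It sets out from 11. Fischer esterification (MeOH, cat. H2SO4, reflux) gives methyl 2-(2,3-dibromo-4,5-dihydroxybenzyl)-3,5-dihydroxy-4-methoxybenzoate F2. F2 is reduced with DIBAL-H (10 equiv) in THF at −78 to 0 °C with a Rochelle-salt work-up, and the route is rejoined at 12.

**Further compounds**
F1 | step 5 | (±)-3-(4,5-diacetoxy-2,3-dibromophenyl)-4,6-dihydroxy-5-methoxyisobenzofuran-1(3H)-one | COc1c(O)cc2C(=O)OC(c3cc(OC(C)=O)c(OC(C)=O)c(Br)c3Br)c2c1O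
F0 | step 6 | none | none
F2 | step 7 | methyl 2-(2,3-dibromo-4,5-dihydroxybenzyl)-3,5-dihydroxy-4-methoxybenzoate | COC(=O)c1cc(O)c(OC)c(O)c1Cc1cc(O)c(O)c(Br)c1Br
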